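The closed vessel starts with undissolved solid substrate and coupling partner. I want to know what the west flask holds at 8.0 h and which option adds target.

| setting | west | north-west | flask |
|---|---|---|---|
| solid substrate | 0.95 M | 0.95 M | 0.95 M |
| coupling partner | 0.665 M | 1 M | 0.665 M |
| remark | the very flask that is asked about, followed so far | run made earlier |  |
| time |  |  | 8.0 h |

| run | time / h | target / % | solid substrate / % |
|---|---|---|---|
| west | 1.00 | 23.7 | 9.9 |
| west | 2.00 | 20.8 | 0.4 |
| west | 3.00 | 20.6 | 0.3 |
| west | 4.00 | 19.5 | 0.9 |
| west | 5.00 | 22.0 | 1.1 |
| west | 6.00 | 20.9 | 0.2 |
| north-west | 0.500 | 25.3 | 42.9 |
| north-west | 1.00 | 31.4 | 0 |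
| north-west | 1.33 | 30.0 | 0 |
| north-west | 2.00 | 26.8 | 0.2 |
| north-west | 2.50 | 28.9 | 0 |
| north-west | 3.00 | 25.9 | 0 |

(scatter of a reading: 1 percentage point)

- green: at 8.0 h take out 90% of the by-product then present, then wait 15 h
- red: at 8.0 h add coupling partner, 50.0% of the amount charged, then wait 15 h
- violet: change nothing and wait 15 h more

- solid, in amounts per volume of the solution: solid substrate
- the volume of additions can be left aside
- what was read earlier has a scatter of 1 percentage point, one standard deviation
- steps under discussion: starting material + coupling partner -> intermediate + by-product; intermediate <-> target; intermediate <-> isomer of the product A; target <-> isomer of the product B; 2 coupling partner -> homo dimer; solid substrate <-> starting material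
- at the start none of the solid substrate is in solution

- target, in percent of the solid substrate first charged, at 8.0 h
- the option that brings most further target ("none" if no option brings more than 2 percentage points) (green / red / violet / none)
- target present, in percent of the solid substrate first charged, after red
- target present, in percent of the solid substrate first charged, after violet

In the west flask the solid substrate reads 0.4% at 2.00 h. From then until 6.00 h the target readings average 20.8%, and the last stands 0.1 percentage points above the first, which is less than the scatter of 1 point. The last 3 readings of the north-west flask, with the same solid and more coupling partner, stand higher, so I take the coupling partner to be what stops the west flask.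

Dividing the rate of target formation by the rate of partner loss removes time. If that ratio stays steady, the integral is simple: target equals a constant times the partner charged, both as fractions of the solid charge. West charges 0.700 of partner per solid, which gives 0.297, the return, meaning target gained per unit of partner. The last 3 north-west readings give 0.258.

Now I turn the question round. Red adds 0.350, so for "none" to be the answer its return would have to fall below 0.0571. The west return, as read, stands at 5.20 times that figure. I therefore commit to 20.8% now, no gain from waiting, and 10 points from red, or 31.1%.

The forecast gives 20.8%, 20.7% after violet, and red as the best option with 29%, lower than my figure, noting that “A late addition has less starting material, but also less dimer loss”.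

The flask gives 20.2%, 20.2% after violet, and 32.3% after red, a gain of 12 points, while green brings 0 points.

    starting material + coupling partner → intermediate + by-product (k = 0.0180 M⁻¹ s⁻¹)
    intermediate ⇌ target (K = 6.10, k = 0.00580 s⁻¹)
    intermediate ⇌ isomer of the product A (K = 2.90, k = 8.50 × 10⁻⁴ s⁻¹)
    target ⇌ isomer of the product B (K = 1.20, k = 4.90 × 10⁻⁴ s⁻¹)
    2 coupling partner → homo dimer (k = 2.20 × 10⁻⁴ M⁻¹ s⁻¹)
    solid substrate ⇌ starting material, rate k6*(cs6 - [starting material]) while solid is left; crystals form when [starting material] > cs6 (solubility = 0.480 M, k = 6.90 × 10⁻⁴ s⁻¹)

At 8.00 h the west flask has 0% of its coupling partner left, the limiting reagent, beside 42.7% of starting material, and the forecast stands right. In the west flask red returns 0.346, higher than the return read from the west run. The neighbour flask charged with 0.57 M of solid substrate has 1.17 of partner per solid, so the return of 0.297 gives 34.7%, and that neighbour flask holds 33.6%.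

The data are simulated for an exercise, noise included.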